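**Retrosynthetic overview**

1. The target is (2S)-2,3-dihydro-3′,3‴-biapigenin: a (2S)-flavanone joined through its ring B carbon C3′ to C3‴ of a flavone. All six phenols are carried as benzyl ethers and freed last by hydrogenolysis.
2. Key disconnection: the C3–C4 bond of the pyranone ring C of the flavanone. The enabling feature is that C4 is an aryl ketone carbon on ring A ortho to the ether oxygen O1, C3 is an unsubstituted CH2, and C2 carries only H and the aryl group. Ring C is therefore the adduct of a ring A salicylaldehyde C–H across the C2=C3 bond of an aryl 1-arylvinyl ether, with C2 set by the catalyst.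
3. The achiral precursor 14 is cut at the biaryl bond (Suzuki–Miyaura) into bromo vinyl ether 8 and flavone boronate 13; both biaryl rings come from 4-(benzyloxy)-3-bromobenzaldehyde.
4. Vinyl ether 8 comes from ortho-formylated 3,5-bis(benzyloxy)phenol and a styrene bromohydrin (Mitsunobu, then dehydrobromination). Boronate 13 comes from a chalcone by oxidative cyclisation and borylation.
5. Ring order: flavone pyranone ring (step 7), biaryl bond (step 9), flavanone ring C together with the C2 stereocentre (step 10).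

Key step: step 10

Assumption: the enantiomer of DTBM-SEGPHOS in step 10 is chosen so that 15 is formed; its sense of induction should be confirmed on a model vinyl ether.

**Route**

Step 1
Reactants: 1 3,5-bis(benzyloxy)phenol
Product: 3 2,4-bis(benzyloxy)-6-hydroxybenzaldehyde, via salicyl alcohol 2 (not isolated)
Conditions: MgCl2, Et3N, (CH2O)n, MeCN, reflux; then 1 M HCl
Reagents that add atoms: paraformaldehyde (as formaldehyde), C=O
Why: Magnesium-phenoxide-directed ortho-formylation (Casnati–Skattebøl reaction): the chelated phenoxide is hydroxymethylated only ortho to the phenol oxygen (both ortho sites are equivalent), and the salicyl alcohol 2 is oxidised in the flask by a second formaldehyde through an Oppenauer-type hydride transfer.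

Step 2
Reactants: 4 4-(benzyloxy)-3-bromobenzaldehyde
Product: 5 1-(benzyloxy)-2-bromo-4-ethenylbenzene
Conditions: Ph3PCH3Br, KOtBu, THF, 0 °C to rt
Reagents that add atoms: methyltriphenylphosphonium bromide, C[P+](c1ccccc1)(c1ccccc1)c1ccccc1.[Br-]
Why: Wittig methylenation of a non-enolisable aryl aldehyde with the unstabilised ylide; the aryl bromide and benzyl ether are inert.

Step 3
Reactants: 5 1-(benzyloxy)-2-bromo-4-ethenylbenzene
Product: 6 rac-1-[4-(benzyloxy)-3-bromophenyl]-2-bromoethan-1-ol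
Conditions: NBS, DMSO/H2O, 0 °C to rt
Reagents that add atoms: N-bromosuccinimide, O=C1CCC(=O)N1Br; water, O
Why: Bromohydrin formation: the bromonium ion of the electron-rich styrene is opened by water at the benzylic carbon (Markovnikov, assisted by the para-benzyloxy group); the carbinol centre is formed racemic, which suffices because step 5 destroys it.

Step 4
Reactants: 3 2,4-bis(benzyloxy)-6-hydroxybenzaldehyde; 6 rac-1-[4-(benzyloxy)-3-bromophenyl]-2-bromoethan-1-ol
Product: 7 rac-2,4-bis(benzyloxy)-6-{1-[4-(benzyloxy)-3-bromophenyl]-2-bromoethoxy}benzaldehyde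
Conditions: PPh3, DIAD, THF, 0 °C to rt
Reagents that add atoms: none
Why: Mitsunobu etherification: the acidic, hydrogen-bonded phenol of 3 displaces the oxyphosphonium of the secondary benzylic alcohol; the configuration of the ether carbon is irrelevant (racemic) because it becomes sp2 in step 5.

Step 5
Reactants: 7 rac-2,4-bis(benzyloxy)-6-{1-[4-(benzyloxy)-3-bromophenyl]-2-bromoethoxy}benzaldehyde
Product: 8 2,4-bis(benzyloxy)-6-({1-[4-(benzyloxy)-3-bromophenyl]ethenyl}oxy)benzaldehyde
Conditions: KOtBu, THF, 0 °C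
Reagents that add atoms: none
Why: E2 dehydrobromination of a β-bromo ether (the classical route to α-alkoxystyrenes): the only β-hydrogen is the benzylic, oxygen-bearing C–H, so only the 1,1-disubstituted vinyl ether can form, and the aldehyde is non-enolisable.

Step 6
Reactants: 9 1-[2,4-bis(benzyloxy)-6-hydroxyphenyl]ethan-1-one; 4 4-(benzyloxy)-3-bromobenzaldehyde
Product: 10 (E)-1-[2,4-bis(benzyloxy)-6-hydroxyphenyl]-3-[4-(benzyloxy)-3-bromophenyl]prop-2-en-1-one
Conditions: KOH, EtOH/THF, rt
Reagents that add atoms: none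
Why: Claisen–Schmidt aldol condensation of a 2′-hydroxyacetophenone with a non-enolisable aldehyde gives the (E)-chalcone under thermodynamic control.

Step 7
Reactants: 10 (E)-1-[2,4-bis(benzyloxy)-6-hydroxyphenyl]-3-[4-(benzyloxy)-3-bromophenyl]prop-2-en-1-one
Product: 12 5,7-bis(benzyloxy)-2-[4-(benzyloxy)-3-bromophenyl]-4H-chromen-4-one, via racemic flavanone 11 (not isolated)
Conditions: I2 (cat.), DMSO, 120 °C
Reagents that add atoms: none
Why: Iodine/DMSO oxidative cyclisation of a 2′-hydroxychalcone: oxa-Michael closure to the racemic flavanone 11 is followed by iodine-mediated dehydrogenation, with DMSO as the terminal oxidant that regenerates iodine.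

Step 8
Reactants: 12 5,7-bis(benzyloxy)-2-[4-(benzyloxy)-3-bromophenyl]-4H-chromen-4-one
Product: 13 5,7-bis(benzyloxy)-2-[4-(benzyloxy)-3-(4,4,5,5-tetramethyl-1,3,2-dioxaborolan-2-yl)phenyl]-4H-chromen-4-one
Conditions: B2pin2, Pd(dppf)Cl2 (cat.), KOAc, 1,4-dioxane, 90 °C
Reagents that add atoms: bis(pinacolato)diboron, CC1(C)OB(OC1(C)C)B1OC(C)(C)C(C)(C)O1
Why: Miyaura borylation of an aryl bromide; the weak base KOAc leaves the chromone and benzyl ethers untouched.

Step 9
Reactants: 8 2,4-bis(benzyloxy)-6-({1-[4-(benzyloxy)-3-bromophenyl]ethenyl}oxy)benzaldehyde; 13 5,7-bis(benzyloxy)-2-[4-(benzyloxy)-3-(4,4,5,5-tetramethyl-1,3,2-dioxaborolan-2-yl)phenyl]-4H-chromen-4-one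
Product: 14 2,4-bis(benzyloxy)-6-[(1-{2′,6-bis(benzyloxy)-5′-[5,7-bis(benzyloxy)-4-oxo-4H-chromen-2-yl]-[1,1′-biphenyl]-3-yl}ethenyl)oxy]benzaldehyde
Conditions: Pd(OAc)2 (cat.), SPhos, K3PO4, toluene/H2O, 80 °C; chromatography on Et3N-deactivated silica
Reagents that add atoms: none
Why: Suzuki–Miyaura coupling with a biarylphosphine ligand suited to the 2,2′-dialkoxybiaryl; the basic medium preserves the acid-labile vinyl ether and the non-enolisable aldehyde.

Step 10
Reactants: 14 2,4-bis(benzyloxy)-6-[(1-{2′,6-bis(benzyloxy)-5′-[5,7-bis(benzyloxy)-4-oxo-4H-chromen-2-yl]-[1,1′-biphenyl]-3-yl}ethenyl)oxy]benzaldehyde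
Product: 15 (2S)-5,7-bis(benzyloxy)-2-{2′,6-bis(benzyloxy)-5′-[5,7-bis(benzyloxy)-4-oxo-4H-chromen-2-yl]-[1,1′-biphenyl]-3-yl}-2,3-dihydro-4H-chromen-4-one
Conditions: [Rh(cod)Cl]2 (cat.), DTBM-SEGPHOS (antipode giving the 2S flavanone), NaB[3,5-(CF3)2C6H3]4, anhydrous degassed 1,4-dioxane, 60 °C
Reagents that add atoms: none
Why: Proposed new method: oxidative addition of the formyl C–H bond of 14 to the cationic monovalent rhodium bisphosphine complex gives an acyl rhodium hydride bound to the vinyl ether alkene; hydride migration to the aryl-bearing alkene carbon (the future C2) gives a seven-membered acyl alkyl rhodacycle, and C–C reductive elimination forms the bond between carbonyl carbon C4 and methylene carbon C3. The closest known reaction type is the rhodium-catalysed enantioselective endo hydroacylation of 1,1-disubstituted alkenes, in which 2-(1-substituted vinyl)benzaldehydes give 3-substituted indan-1-ones and ortho-allylbenzaldehydes give tetralones; what is new is the enol ether oxygen inside the tether. The pyranone ring C closes in a formal 6-endo-trig mode, the acyl carbon attacking the terminal CH2 with both alkene carbons ending in the ring. The single new stereocentre C2 is created when hydride is delivered to one enantiotopic face of the 1,1-disubstituted alkene, and that face is chosen by the C2-symmetric bisphosphine on rhodium (pure catalyst control, as 14 is achiral). The step needs endo over exo regioselectivity and cyclisation over decarbonylation: the exo path would require a tertiary, benzylic α-aryloxy alkyl rhodium and a quaternary-centre-forming reductive elimination to a 2-aryl-2-methylbenzofuran-3-one, which the 1,1-disubstitution disfavours, while the chelating bisphosphine with a non-coordinating anion keeps a site free for the tethered alkene and the flanking benzyloxy oxygen can stabilise the acyl rhodium species against CO extrusion.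

Step 11
Reactants: 15 (2S)-5,7-bis(benzyloxy)-2-{2′,6-bis(benzyloxy)-5′-[5,7-bis(benzyloxy)-4-oxo-4H-chromen-2-yl]-[1,1′-biphenyl]-3-yl}-2,3-dihydro-4H-chromen-4-one
Product: 16 (2S)-2-[5′-(5,7-dihydroxy-4-oxo-4H-chromen-2-yl)-2′,6-dihydroxy-[1,1′-biphenyl]-3-yl]-5,7-dihydroxy-2,3-dihydro-4H-chromen-4-one
Conditions: H2 (1 atm), Pd/C (10 % palladium on carbon), EtOAc/MeOH, rt
Reagents that add atoms: none
Why: Catalytic hydrogenolysis of six aryl benzyl ethers under neutral conditions, at which the C2 stereocentre (no base, no strong acid) and the two pyranone carbonyls should not react.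

**Compound list**

1 | 3,5-bis(benzyloxy)phenol | Oc1cc(OCc2ccccc2)cc(OCc2ccccc2)c1 | starting material
2 | 3,5-bis(benzyloxy)-2-(hydroxymethyl)phenol (salicyl alcohol, present as its magnesium salt) | OCc1c(O)cc(OCc2ccccc2)cc1OCc1ccccc1 | intermediate
3 | 2,4-bis(benzyloxy)-6-hydroxybenzaldehyde | O=Cc1c(O)cc(OCc2ccccc2)cc1OCc1ccccc1 | intermediate
4 | 4-(benzyloxy)-3-bromobenzaldehyde | O=Cc1ccc(OCc2ccccc2)c(Br)c1 | starting material
5 | 1-(benzyloxy)-2-bromo-4-ethenylbenzene | C=Cc1ccc(OCc2ccccc2)c(Br)c1 | intermediate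
6 | rac-1-[4-(benzyloxy)-3-bromophenyl]-2-bromoethan-1-ol | OC(CBr)c1ccc(OCc2ccccc2)c(Br)c1 | intermediate
7 | rac-2,4-bis(benzyloxy)-6-{1-[4-(benzyloxy)-3-bromophenyl]-2-bromoethoxy}benzaldehyde | O=Cc1c(OC(CBr)c2ccc(OCc3ccccc3)c(Br)c2)cc(OCc2ccccc2)cc1OCc1ccccc1 | intermediate
8 | 2,4-bis(benzyloxy)-6-({1-[4-(benzyloxy)-3-bromophenyl]ethenyl}oxy)benzaldehyde | O=Cc1c(OC(=C)c2ccc(OCc3ccccc3)c(Br)c2)cc(OCc2ccccc2)cc1OCc1ccccc1 | intermediate
9 | 1-[2,4-bis(benzyloxy)-6-hydroxyphenyl]ethan-1-one | CC(=O)c1c(O)cc(OCc2ccccc2)cc1OCc1ccccc1 | starting material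
10 | (E)-1-[2,4-bis(benzyloxy)-6-hydroxyphenyl]-3-[4-(benzyloxy)-3-bromophenyl]prop-2-en-1-one | O=C(/C=C/c1ccc(OCc2ccccc2)c(Br)c1)c1c(O)cc(OCc2ccccc2)cc1OCc1ccccc1 | intermediate
11 | rac-5,7-bis(benzyloxy)-2-[4-(benzyloxy)-3-bromophenyl]-2,3-dihydro-4H-chromen-4-one | O=C1CC(c2ccc(OCc3ccccc3)c(Br)c2)Oc2cc(OCc3ccccc3)cc(OCc3ccccc3)c21 | intermediate
12 | 5,7-bis(benzyloxy)-2-[4-(benzyloxy)-3-bromophenyl]-4H-chromen-4-one | O=c1cc(-c2ccc(OCc3ccccc3)c(Br)c2)oc2cc(OCc3ccccc3)cc(OCc3ccccc3)c12 | intermediate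
13 | 5,7-bis(benzyloxy)-2-[4-(benzyloxy)-3-(4,4,5,5-tetramethyl-1,3,2-dioxaborolan-2-yl)phenyl]-4H-chromen-4-one | O=c1cc(-c2ccc(OCc3ccccc3)c(B3OC(C)(C)C(C)(C)O3)c2)oc2cc(OCc3ccccc3)cc(OCc3ccccc3)c12 | intermediate
14 | 2,4-bis(benzyloxy)-6-[(1-{2′,6-bis(benzyloxy)-5′-[5,7-bis(benzyloxy)-4-oxo-4H-chromen-2-yl]-[1,1′-biphenyl]-3-yl}ethenyl)oxy]benzaldehyde | O=Cc1c(OC(=C)c2ccc(OCc3ccccc3)c(-c3cc(-c4cc(=O)c5c(OCc6ccccc6)cc(OCc6ccccc6)cc5o4)ccc3OCc3ccccc3)c2)cc(OCc2ccccc2)cc1OCc1ccccc1 | intermediate
15 | (2S)-5,7-bis(benzyloxy)-2-{2′,6-bis(benzyloxy)-5′-[5,7-bis(benzyloxy)-4-oxo-4H-chromen-2-yl]-[1,1′-biphenyl]-3-yl}-2,3-dihydro-4H-chromen-4-one | O=C1C[C@@H](c2ccc(OCc3ccccc3)c(-c3cc(-c4cc(=O)c5c(OCc6ccccc6)cc(OCc6ccccc6)cc5o4)ccc3OCc3ccccc3)c2)Oc2cc(OCc3ccccc3)cc(OCc3ccccc3)c21 | intermediate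
16 | (2S)-2-[5′-(5,7-dihydroxy-4-oxo-4H-chromen-2-yl)-2′,6-dihydroxy-[1,1′-biphenyl]-3-yl]-5,7-dihydroxy-2,3-dihydro-4H-chromen-4-one | O=C1C[C@@H](c2ccc(O)c(-c3cc(-c4cc(=O)c5c(O)cc(O)cc5o4)ccc3O)c2)Oc2cc(O)cc(O)c21 | target

**Step count and risks**

Total steps: 11. Longest linear sequence: 7 steps (steps 2, 3, 4, 5, 9, 10 and 11, from 4 to 16).

Steps most likely to fail:

1. Step 10 (proposed new method). The acyl rhodium hydride may extrude carbon monoxide before the alkene inserts, closure may take the exo course, hydride delivery may show poor facial selectivity, or adventitious acid may hydrolyse the vinyl ether. The fallback uses known chemistry, sets out from 12 and 9, and comes back at 15. Bromoflavone 12 is coupled at the bromide with commercial [2-(benzyloxy)-5-chlorophenyl]boronic acid (OB(O)c1cc(Cl)ccc1OCc1ccccc1; Pd(PPh3)4, Na2CO3, DME/H2O, 80 °C) to give 5,7-bis(benzyloxy)-2-[2′,6-bis(benzyloxy)-5′-chloro-[1,1′-biphenyl]-3-yl]-4H-chromen-4-one F1. Palladium-catalysed borylation of the aryl chloride with B2(OH)4 (Pd(OAc)2, XPhos, KOAc, EtOH, 80 °C) gives {2′,6-bis(benzyloxy)-5′-[5,7-bis(benzyloxy)-4-oxo-4H-chromen-2-yl]-[1,1′-biphenyl]-3-yl}boronic acid F2. Separately, 9 is condensed with Me2NCH(OMe)2 (toluene, 100 °C) to (E)-1-[2,4-bis(benzyloxy)-6-hydroxyphenyl]-3-(dimethylamino)prop-2-en-1-one F3, which closes with HCl in CH2Cl2 to 5,7-bis(benzyloxy)-4H-chromen-4-one F4. Enantioselective conjugate addition of F2 to F4 with divalent palladium (Pd(OCOCF3)2, the t-BuPyOx antipode that delivers the 2S product, NH4PF6, H2O, ClCH2CH2Cl, 60 °C) would then form the C2–aryl bond instead of C3–C4 and give 15 under non-basic conditions that should not racemise the flavanone.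

2. Step 4. The oxyphosphonium of the para-alkoxybenzylic alcohol may ionise, leading to C-alkylation of the electron-rich ring or loss of the alcohol by elimination before the hindered, hydrogen-bonded phenol attacks at oxygen. The fallback sets out from 4 (with 3) and comes back at 8, replacing steps 2 to 5. Ohira–Bestmann homologation of 4 (dimethyl (1-diazo-2-oxopropyl)phosphonate, K2CO3, MeOH, rt) gives 1-(benzyloxy)-2-bromo-4-ethynylbenzene F5. Markovnikov hydrophenoxylation of F5 with phenol 3 under monovalent gold catalysis ([Au(IPr)Cl]/AgNTf2, IPr = 1,3-bis(2,6-diisopropylphenyl)imidazol-2-ylidene, toluene, 80 °C) would give vinyl ether 8 directly.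

3. Step 11. Over-reduction may occur (hydrogenolysis of the benzylic C2–O1 bond to a dihydrochalcone, or reduction of the C4 carbonyl or the flavone C2=C3 bond), or the debenzylation may stall on the poorly soluble partly deprotected material. The fallback sets out from 15 and comes back at 16 without a new compound: non-reductive Lewis-acid debenzylation with BCl3 and pentamethylbenzene as benzyl-cation scavenger (CH2Cl2, −78 °C, quenched with MeOH at low temperature), which cleaves aryl benzyl ethers without hydrogen and cold enough that acid-promoted ring opening of the flavanone should not compete.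

**Further compounds**

F1 | step 10 | 5,7-bis(benzyloxy)-2-[2′,6-bis(benzyloxy)-5′-chloro-[1,1′-biphenyl]-3-yl]-4H-chromen-4-one | O=c1cc(-c2ccc(OCc3ccccc3)c(-c3cc(Cl)ccc3OCc3ccccc3)c2)oc2cc(OCc3ccccc3)cc(OCc3ccccc3)c12
F2 | step 10 | {2′,6-bis(benzyloxy)-5′-[5,7-bis(benzyloxy)-4-oxo-4H-chromen-2-yl]-[1,1′-biphenyl]-3-yl}boronic acid | O=c1cc(-c2ccc(OCc3ccccc3)c(-c3cc(B(O)O)ccc3OCc3ccccc3)c2)oc2cc(OCc3ccccc3)cc(OCc3ccccc3)c12
F3 | step 10 | (E)-1-[2,4-bis(benzyloxy)-6-hydroxyphenyl]-3-(dimethylamino)prop-2-en-1-one | CN(C)/C=C/C(=O)c1c(O)cc(OCc2ccccc2)cc1OCc1ccccc1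
F4 | step 10 | 5,7-bis(benzyloxy)-4H-chromen-4-one | O=c1ccoc2cc(OCc3ccccc3)cc(OCc3ccccc3)c12
F5 | step 4 | 1-(benzyloxy)-2-bromo-4-ethynylbenzene | C#Cc1ccc(OCc2ccccc2)c(Br)c1
F0 | step 11 | none | none
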